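**Retrosynthetic overview**
- The strategy rests on C3 and C4 of ring C: the C3 hydroxyl and the C4 carbonyl of the 3-hydroxy-4-pyranone are the enol form of an oxidised acyloin, so the C3–C4 bond is the retron of a benzoin union of two formyl carbons.
- Target ⇐ hydrogenolysis of two benzyl ethers ⇐ flavonol ⇐ dehydrogenation of a dihydroflavonol (ketol) ⇐ carbene-catalysed benzoin closure of ring C (C3–C4) in a dialdehyde, with one formyl group on ring A and one on the carbon between O1 and ring B.
- Dialdehyde ⇐ diol ⇐ ester aldehyde ⇐ O-alkylation (O1–C2) of a ring A salicylaldehyde with an α-bromo arylacetate.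
- Ring A aldehyde from 2,4,6-trihydroxybenzaldehyde (benzylation, methylation, Elbs para-hydroxylation, methylation). Ring B ester from (3-bromo-4-methoxyphenyl)acetic acid and an alkene from methyl (2R)-3-hydroxy-2-methylpropanoate, joined by B-alkyl Suzuki–Miyaura coupling.
- Rings A and B are bought; ring C is the only ring made (step 14); the single stereocentre is bought.

Key step: step 14

Remark: the ether carbon (later C2) and the carbinol carbon (later C3) are carried as mixtures of configurations from 17 to 21 and are drawn without configuration, because both become sp2 in 23. Both hydroxyl protecting groups are benzyl ethers so that one hydrogenolysis ends the route.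

**Step 1**
Reactants: 1 2,4,6-trihydroxybenzaldehyde
Product: 2 4-(benzyloxy)-2,6-dihydroxybenzaldehyde
Conditions: BnBr (1.0 equiv), NaHCO3 (1.1 equiv), DMF, rt
Reagents that add atoms: benzyl bromide, BrCc1ccccc1
Why: Williamson etherification: the 4-hydroxyl lies para to the formyl group and is not held in a hydrogen bond, so it is the most acidic and should be alkylated first when one equivalent of halide and a weak base are used.

**Step 2**
Reactants: 2 4-(benzyloxy)-2,6-dihydroxybenzaldehyde
Product: 3 4-(benzyloxy)-2-hydroxy-6-methoxybenzaldehyde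
Conditions: MeI (1.05 equiv), K2CO3 (1.0 equiv), acetone, rt
Reagents that add atoms: iodomethane, CI
Why: Williamson methylation: the two hydroxyls are equivalent, and once one is methylated the other is held in a hydrogen bond to the formyl oxygen and should resist the single equivalent of MeI.

**Step 3**
Reactants: 3 4-(benzyloxy)-2-hydroxy-6-methoxybenzaldehyde
Product: 5 4-(benzyloxy)-2,5-dihydroxy-6-methoxybenzaldehyde, via potassium aryl sulfate 4 (not isolated)
Conditions: K2S2O8 (1.1 equiv), aq KOH, pyridine, 0 °C → rt; then aq HCl, 80 °C, N2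
Reagents that add atoms: potassium peroxodisulfate, [K+].[K+].[O-]S(=O)(=O)OOS(=O)(=O)[O-]
Why: Elbs persulfate oxidation: the phenoxide attacks peroxodisulfate through the carbon para to its oxygen (C5) and acid hydrolysis of the aryl sulfate should free the hydroquinone, so the fourth ring oxygen enters at the position that the later 6-methoxy group of the flavonol requires.

**Step 4**
Reactants: 5 4-(benzyloxy)-2,5-dihydroxy-6-methoxybenzaldehyde
Product: 6 4-(benzyloxy)-2-hydroxy-5,6-dimethoxybenzaldehyde
Conditions: MeI (1.05 equiv), K2CO3 (1.0 equiv), acetone, rt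
Reagents that add atoms: iodomethane, CI
Why: Williamson methylation: the new 5-hydroxyl is free whereas the 2-hydroxyl is chelated to the formyl group, so one equivalent of MeI should methylate only the former.

**Step 5**
Reactants: 7 methyl (2R)-3-hydroxy-2-methylpropanoate
Product: 8 methyl (2R)-3-(benzyloxy)-2-methylpropanoate
Conditions: BnOC(=NH)CCl3, TfOH (cat.), CH2Cl2/cyclohexane, 0 °C → rt
Reagents that add atoms: benzyl 2,2,2-trichloroacetimidate, N=C(OCc1ccccc1)C(Cl)(Cl)Cl
Why: Acid-catalysed O-benzylation by a trichloroacetimidate: no base is present, so the β-hydroxy ester can neither eliminate nor epimerise and the stereocentre is carried over unchanged.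

**Step 6**
Reactants: 8 methyl (2R)-3-(benzyloxy)-2-methylpropanoate
Product: 9 (2R)-3-(benzyloxy)-2-methylpropanal
Conditions: i-Bu2AlH (1.05 equiv), CH2Cl2, −78 °C; then aq KNaC4H4O6
Reagents that add atoms: none
Why: Partial reduction of an ester by i-Bu2AlH: at −78 °C the tetrahedral aluminium alkoxide persists until work-up, which should release the aldehyde without loss of the α-stereocentre if the product is kept cold and used at once.

**Step 7**
Reactants: 9 (2R)-3-(benzyloxy)-2-methylpropanal
Product: 10 {[(2S)-2-methylbut-3-en-1-yl]oxy}methylbenzene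
Conditions: Ph3PCH3Br, KN(SiMe3)2, THF, 0 °C; then 9, −78 °C → rt
Reagents that add atoms: methyltriphenylphosphonium bromide, C[P+](c1ccccc1)(c1ccccc1)c1ccccc1.[Br-]
Why: Wittig methylenation: the non-stabilised ylide adds to the aldehyde faster than it deprotonates the α-carbon, so the configuration is kept (the descriptor changes from R to S only because the priorities change).

**Step 8**
Reactants: 11 (3-bromo-4-methoxyphenyl)acetic acid
Product: 12 methyl (3-bromo-4-methoxyphenyl)acetate
Conditions: MeOH, H2SO4 (cat.), reflux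
Reagents that add atoms: methanol, CO
Why: Fischer esterification of the arylacetic acid in excess methanol; the aryl bromide and the aryl ether are inert.

**Step 9**
Reactants: 10 {[(2S)-2-methylbut-3-en-1-yl]oxy}methylbenzene; 12 methyl (3-bromo-4-methoxyphenyl)acetate
Product: 14 methyl {3-[(3S)-4-(benzyloxy)-3-methylbutyl]-4-methoxyphenyl}acetate, via B-alkyl-9-borabicyclononane 13 (not isolated)
Conditions: 9-BBN-H, THF, 0 °C → rt; then 12, PdCl2(dppf) (5 mol %), K3PO4 (3 M aq), DMF, 60 °C
Reagents that add atoms: none
Why: Anti-Markovnikov hydroboration of the terminal alkene by 9-BBN-H followed by B-alkyl Suzuki–Miyaura coupling at the aryl bromide: the stereocentre is not at a reacting carbon, and the phosphate base should leave the methyl ester intact.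

**Step 10**
Reactants: 14 methyl {3-[(3S)-4-(benzyloxy)-3-methylbutyl]-4-methoxyphenyl}acetate
Product: 17 methyl 2-bromo-2-{3-[(3S)-4-(benzyloxy)-3-methylbutyl]-4-methoxyphenyl}acetate (mixture at C2), via lithium ester enolate 15 (not isolated), via trimethylsilyl ketene acetal 16 (not isolated)
Conditions: LiN(SiMe3)2, THF, −78 °C; Me3SiCl; then NBS, −78 → 0 °C
Reagents that add atoms: N-bromosuccinimide, O=C1CCC(=O)N1Br
Why: α-Bromination of an ester through its silyl ketene acetal: the amide base removes only the arylacetate α-proton, and NBS should brominate the electron-rich ketene acetal at low temperature rather than the other benzylic positions or the arenes; the new C–Br centre forms as a mixture, which has no consequence.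

**Step 11**
Reactants: 6 4-(benzyloxy)-2-hydroxy-5,6-dimethoxybenzaldehyde; 17 methyl 2-bromo-2-{3-[(3S)-4-(benzyloxy)-3-methylbutyl]-4-methoxyphenyl}acetate
Product: 18 methyl 2-[5-(benzyloxy)-2-formyl-3,4-dimethoxyphenoxy]-2-{3-[(3S)-4-(benzyloxy)-3-methylbutyl]-4-methoxyphenyl}acetate
Conditions: K2CO3 (1.2 equiv), DMF, rt
Reagents that add atoms: none
Why: Williamson-type SN2 O-alkylation of the phenoxide by the doubly activated secondary bromide (benzylic and α to the ester), run at room temperature with carbonate so that the product is not enolised toward the neighbouring formyl group.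

**Step 12**
Reactants: 18 methyl 2-[5-(benzyloxy)-2-formyl-3,4-dimethoxyphenoxy]-2-{3-[(3S)-4-(benzyloxy)-3-methylbutyl]-4-methoxyphenyl}acetate
Product: 19 2-[5-(benzyloxy)-2-(hydroxymethyl)-3,4-dimethoxyphenoxy]-2-{3-[(3S)-4-(benzyloxy)-3-methylbutyl]-4-methoxyphenyl}ethan-1-ol
Conditions: LiAlH4, THF, 0 °C
Reagents that add atoms: none
Why: Hydride reduction by LiAlH4 of the ester and the aldehyde in one operation to the diol; aryl and benzyl ethers are inert.

**Step 13**
Reactants: 19 2-[5-(benzyloxy)-2-(hydroxymethyl)-3,4-dimethoxyphenoxy]-2-{3-[(3S)-4-(benzyloxy)-3-methylbutyl]-4-methoxyphenyl}ethan-1-ol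
Product: 20 4-(benzyloxy)-2-(1-{3-[(3S)-4-(benzyloxy)-3-methylbutyl]-4-methoxyphenyl}-2-oxoethoxy)-5,6-dimethoxybenzaldehyde
Conditions: Dess–Martin periodinane (2.5 equiv), pyridine, CH2Cl2, 0 °C → rt
Reagents that add atoms: none
Why: Dess–Martin oxidation of the benzylic and the primary alcohol to the dialdehyde under buffered, non-basic conditions that should spare the enolisable α-aryloxy aldehyde, which is used at once.

**Step 14**
Reactants: 20 4-(benzyloxy)-2-(1-{3-[(3S)-4-(benzyloxy)-3-methylbutyl]-4-methoxyphenyl}-2-oxoethoxy)-5,6-dimethoxybenzaldehyde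
Product: 21 7-(benzyloxy)-2-{3-[(3S)-4-(benzyloxy)-3-methylbutyl]-4-methoxyphenyl}-3-hydroxy-5,6-dimethoxy-2,3-dihydro-4H-chromen-4-one (mixture at C2 and C3)
Conditions: 2-mesityl-6,7-dihydro-5H-pyrrolo[2,1-c][1,2,4]triazol-2-ium chloride (20 mol %), DBU (15 mol %), THF (0.01 M), argon, rt
Reagents that add atoms: none
Why: Proposed new method: the free carbene adds to a formyl group, proton transfer gives the enaminol that acts as an acyl anion, its nucleophilic carbon attacks the other formyl carbon held six atoms away, and collapse of the adduct releases the carbene and the ketol, so that C3–C4 is formed and ring C closes in a 6-exo-trig mode. The closest known reaction type is the carbene-catalysed intramolecular crossed benzoin reaction of 2-(2-oxoalkoxy)benzaldehydes to 3-hydroxychroman-4-ones, where the acceptor is a ketone; an aldehyde acceptor that carries an α-aryloxy and an α-aryl group has not been shown. The new carbinol centre at C3 is not controlled and need not be, because C2 and C3 both become sp2 in step 15, and an isomeric ketol with the carbonyl at C3 would share the enediol of 21 and give the same dione. The selectivity that is needed is closure ahead of three drains: intermolecular acyloin coupling, enolisation of the α-aryloxy aldehyde followed by five-ring aldol closure, and loss of the ring A aryloxide from an acyl anion formed at the tether formyl group. The six-atom tether, high dilution and a base charge kept below the azolium charge (no free amidine) are meant to secure the first two, whereas the third is held back only by the modest leaving-group ability of the electron-rich ring A aryloxide and is the main risk of the route.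

**Step 15**
Reactants: 21 7-(benzyloxy)-2-{3-[(3S)-4-(benzyloxy)-3-methylbutyl]-4-methoxyphenyl}-3-hydroxy-5,6-dimethoxy-2,3-dihydro-4H-chromen-4-one
Product: 23 7-(benzyloxy)-2-{3-[(3S)-4-(benzyloxy)-3-methylbutyl]-4-methoxyphenyl}-3-hydroxy-5,6-dimethoxy-4H-chromen-4-one, via chromane-3,4-dione 22 (not isolated)
Conditions: I2 (1.1 equiv), KOAc (3 equiv), AcOH, 90 °C
Reagents that add atoms: none
Why: Dehydrogenation of a dihydroflavonol by iodine and potassium acetate: the ketol enolises, is oxidised to the 3,4-dione and this tautomerises to the 3-hydroxy-4-pyranone, which erases the C2 and C3 centres; benzyl ethers are stable to warm acetic acid.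

**Step 16**
Reactants: 23 7-(benzyloxy)-2-{3-[(3S)-4-(benzyloxy)-3-methylbutyl]-4-methoxyphenyl}-3-hydroxy-5,6-dimethoxy-4H-chromen-4-one
Product: 24 3,7-dihydroxy-2-{3-[(3S)-4-hydroxy-3-methylbutyl]-4-methoxyphenyl}-5,6-dimethoxy-4H-chromen-4-one
Conditions: H2 (1 atm), Pd/C (10 wt %), EtOAc/MeOH, rt
Reagents that add atoms: none
Why: Catalytic hydrogenolysis of the aryl and the alkyl benzyl ether over palladium; the 4-pyranone double bond of the flavonol and the remote stereocentre are not expected to be touched at one atmosphere.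

**Compound list**
1 | 2,4,6-trihydroxybenzaldehyde | O=Cc1c(O)cc(O)cc1O | starting material
2 | 4-(benzyloxy)-2,6-dihydroxybenzaldehyde | O=Cc1c(O)cc(OCc2ccccc2)cc1O | intermediate
3 | 4-(benzyloxy)-2-hydroxy-6-methoxybenzaldehyde | COc1cc(OCc2ccccc2)cc(O)c1C=O | intermediate
4 | potassium 6-(benzyloxy)-3-formyl-4-hydroxy-2-methoxyphenyl sulfate | COc1c(C=O)c(O)cc(OCc2ccccc2)c1OS(=O)(=O)[O-].[K+] | intermediate (not isolated)
5 | 4-(benzyloxy)-2,5-dihydroxy-6-methoxybenzaldehyde | COc1c(C=O)c(O)cc(OCc2ccccc2)c1O | intermediate
6 | 4-(benzyloxy)-2-hydroxy-5,6-dimethoxybenzaldehyde | COc1c(C=O)c(O)cc(OCc2ccccc2)c1OC | intermediate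
7 | methyl (2R)-3-hydroxy-2-methylpropanoate | COC(=O)[C@H](C)CO | starting material
8 | methyl (2R)-3-(benzyloxy)-2-methylpropanoate | COC(=O)[C@H](C)COCc1ccccc1 | intermediate
9 | (2R)-3-(benzyloxy)-2-methylpropanal | O=C[C@H](C)COCc1ccccc1 | intermediate
10 | {[(2S)-2-methylbut-3-en-1-yl]oxy}methylbenzene | C=C[C@H](C)COCc1ccccc1 | intermediate
11 | (3-bromo-4-methoxyphenyl)acetic acid | COc1ccc(CC(=O)O)cc1Br | starting material
12 | methyl (3-bromo-4-methoxyphenyl)acetate | COC(=O)Cc1ccc(OC)c(Br)c1 | intermediate
13 | 9-[(3S)-4-(benzyloxy)-3-methylbutyl]-9-borabicyclo[3.3.1]nonane | B1(CC[C@H](C)COCc2ccccc2)C2CCCC1CCC2 | intermediate (not isolated)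
14 | methyl {3-[(3S)-4-(benzyloxy)-3-methylbutyl]-4-methoxyphenyl}acetate | COC(=O)Cc1ccc(OC)c(CC[C@H](C)COCc2ccccc2)c1 | intermediate
15 | lithium enolate of 14 (lithium 2-{3-[(3S)-4-(benzyloxy)-3-methylbutyl]-4-methoxyphenyl}-1-methoxyethen-1-olate) | COC([O-])=Cc1ccc(OC)c(CC[C@H](C)COCc2ccccc2)c1.[Li+] | intermediate (not isolated)
16 | trimethylsilyl ketene acetal of 14 ({[2-{3-[(3S)-4-(benzyloxy)-3-methylbutyl]-4-methoxyphenyl}-1-methoxyethenyl]oxy}trimethylsilane) | COC(O[Si](C)(C)C)=Cc1ccc(OC)c(CC[C@H](C)COCc2ccccc2)c1 | intermediate (not isolated)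
17 | methyl 2-bromo-2-{3-[(3S)-4-(benzyloxy)-3-methylbutyl]-4-methoxyphenyl}acetate | COC(=O)C(Br)c1ccc(OC)c(CC[C@H](C)COCc2ccccc2)c1 | intermediate
18 | methyl 2-[5-(benzyloxy)-2-formyl-3,4-dimethoxyphenoxy]-2-{3-[(3S)-4-(benzyloxy)-3-methylbutyl]-4-methoxyphenyl}acetate | COC(=O)C(Oc1cc(OCc2ccccc2)c(OC)c(OC)c1C=O)c1ccc(OC)c(CC[C@H](C)COCc2ccccc2)c1 | intermediate
19 | 2-[5-(benzyloxy)-2-(hydroxymethyl)-3,4-dimethoxyphenoxy]-2-{3-[(3S)-4-(benzyloxy)-3-methylbutyl]-4-methoxyphenyl}ethan-1-ol | OCC(Oc1cc(OCc2ccccc2)c(OC)c(OC)c1CO)c1ccc(OC)c(CC[C@H](C)COCc2ccccc2)c1 | intermediate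
20 | 4-(benzyloxy)-2-(1-{3-[(3S)-4-(benzyloxy)-3-methylbutyl]-4-methoxyphenyl}-2-oxoethoxy)-5,6-dimethoxybenzaldehyde | O=CC(Oc1cc(OCc2ccccc2)c(OC)c(OC)c1C=O)c1ccc(OC)c(CC[C@H](C)COCc2ccccc2)c1 | intermediate
21 | 7-(benzyloxy)-2-{3-[(3S)-4-(benzyloxy)-3-methylbutyl]-4-methoxyphenyl}-3-hydroxy-5,6-dimethoxy-2,3-dihydro-4H-chromen-4-one | COc1ccc(C2Oc3cc(OCc4ccccc4)c(OC)c(OC)c3C(=O)C2O)cc1CC[C@H](C)COCc1ccccc1 | intermediate
22 | 7-(benzyloxy)-2-{3-[(3S)-4-(benzyloxy)-3-methylbutyl]-4-methoxyphenyl}-5,6-dimethoxy-2H-chromene-3,4-dione | COc1ccc(C2Oc3cc(OCc4ccccc4)c(OC)c(OC)c3C(=O)C2=O)cc1CC[C@H](C)COCc1ccccc1 | intermediate (not isolated)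
23 | 7-(benzyloxy)-2-{3-[(3S)-4-(benzyloxy)-3-methylbutyl]-4-methoxyphenyl}-3-hydroxy-5,6-dimethoxy-4H-chromen-4-one | COc1ccc(-c2oc3cc(OCc4ccccc4)c(OC)c(OC)c3c(=O)c2O)cc1CC[C@H](C)COCc1ccccc1 | intermediate
24 | 3,7-dihydroxy-2-{3-[(3S)-4-hydroxy-3-methylbutyl]-4-methoxyphenyl}-5,6-dimethoxy-4H-chromen-4-one | COc1ccc(-c2oc3cc(O)c(OC)c(OC)c3c(=O)c2O)cc1CC[C@H](C)CO | target

**Step count**
Total: 16 steps. Longest linear sequence: 11 steps (from 7 through steps 5, 6, 7, 9, 10, 11, 12, 13, 14, 15, 16).

**Steps most likely to fail**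

Step 14 (key step, proposed new method). The carbene may engage the more electrophilic tether formyl group, and the acyl anion formed there can expel the ring A aryloxide from the neighbouring carbon (internal redox) before it adds to the hindered, electron-rich ring A formyl group. Enolisation of the α-aryloxy aldehyde with five-ring aldol closure and intermolecular coupling are further drains. The fallback uses known chemistry and replaces umpolung by reductive coupling. It sets out from dialdehyde 20: intramolecular pinacol coupling with SmI2 (THF, t-BuOH, −78 °C) should give 7-(benzyloxy)-2-{3-[(3S)-4-(benzyloxy)-3-methylbutyl]-4-methoxyphenyl}-5,6-dimethoxy-3,4-dihydro-2H-chromene-3,4-diol F1 as a diastereomer mixture. Twofold Swern oxidation of F1 (DMSO, (COCl)2, CH2Cl2, −78 °C; then Et3N, → rt) should pass through dione 22 and return to the route at flavonol 23.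

Step 3. The electron-rich phenoxide may be consumed by over-oxidation to dark polymeric material while conversion to the aryl sulfate stays low, and the benzyl ether may be lost during the hot acid hydrolysis. The fallback sets out from 3 and changes the mode of oxygenation: Teuber oxidation with ON(SO3K)2 (KH2PO4 buffer, acetone/H2O, rt) at the free para position should give 4-(benzyloxy)-2-methoxy-3,6-dioxocyclohexa-1,4-diene-1-carbaldehyde F2. Reduction of F2 with Na2S2O4 (H2O/EtOAc, rt) should return to the route at hydroquinone 5 without any acid treatment.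

Step 11. After O-alkylation the product may be deprotonated by carbonate at the carbon between the ester and the aryloxy group and close a five-membered ring onto the neighbouring formyl group; the bromide may also be lost to solvolysis before it is captured by the hindered, chelated phenol. The fallback sets out from 14 and forms the ether under neutral conditions: hydroxylation of the potassium enolate (KN(SiMe3)2, THF, −78 °C; then 3-phenyl-2-(phenylsulfonyl)oxaziridine) should give methyl 2-hydroxy-2-{3-[(3S)-4-(benzyloxy)-3-methylbutyl]-4-methoxyphenyl}acetate F3. Mitsunobu etherification of F3 with phenol 6 (PPh3, diisopropyl azodicarboxylate, toluene, 0 °C → rt) should return to the route at 18.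

**Further compounds**
F1 | step 14 | 7-(benzyloxy)-2-{3-[(3S)-4-(benzyloxy)-3-methylbutyl]-4-methoxyphenyl}-5,6-dimethoxy-3,4-dihydro-2H-chromene-3,4-diol | COc1ccc(C2Oc3cc(OCc4ccccc4)c(OC)c(OC)c3C(O)C2O)cc1CC[C@H](C)COCc1ccccc1
F2 | step 3 | 4-(benzyloxy)-2-methoxy-3,6-dioxocyclohexa-1,4-diene-1-carbaldehyde | O=CC1=C(OC)C(=O)C(OCc2ccccc2)=CC1=O
F3 | step 11 | methyl 2-hydroxy-2-{3-[(3S)-4-(benzyloxy)-3-methylbutyl]-4-methoxyphenyl}acetate | COC(=O)C(O)c1ccc(OC)c(CC[C@H](C)COCc2ccccc2)c1
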